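**Retrosynthetic overview**

1. Endgame: the phloroglucinol dialdehyde is unveiled last from a 2,4,6-trimethoxyphenyl group (dibromination, bromine–lithium exchange/formylation, thiolate demethylation); the hydroxyisopropyl group comes from a methyl ester.
2. Key disconnection, rings A and B together: an intramolecular Diels–Alder reaction of an acyclic 2-(methoxycarbonyl)-1,3-diene with the remote π bond of a tethered 1,3-disubstituted allene. It forms the bond from the ring CH2 to the methyl-bearing ring CH and the ring-fusion bond from the sp2 ring-fusion carbon to the ring-fusion CH.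
3. Enabling feature: the trisubstituted C=C of ring A (quaternary C–CH=C) is exocyclic to ring B at the ring-fusion carbon and is flanked there by the CH(CH3) of ring B. It is the untouched half of an allene, and ring B is the cyclohexene of the cycloaddition, with the ester on the future C(CH3)2OH carbon.
4. The acyclic precursor carries the benzylic/quaternary stereodiad, built on 5,7-dimethoxycoumarin (asymmetric conjugate addition of isobutyl, then allylation and methylation anti to it). The lactone C=O becomes alkyne, (S)-propargylic alcohol and then (Sa)-allene; the allyl group becomes aldehyde and then (Z)-2-vinyl enoate.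
5. Ring order: the arene is purchased in the coumarin, the pyranone ring is opened in step 5, and rings A and B close simultaneously in step 14.

Key step: step 14

Remark: the CIP descriptors of the benzylic and quaternary carbons switch between R and S along the route only because substituent priorities change; after step 3 no bond at either centre is made or broken.

**Route**

Step 1
Reactants: 1 5,7-dimethoxycoumarin
Product: 2 (4S)-5,7-dimethoxy-4-(2-methylpropyl)-3,4-dihydro-2H-chromen-2-one
Conditions: i-BuMgBr, CuBr·SMe2 (5 mol%), 1-[2-(diphenylphosphino)ferrocenyl]ethyldicyclohexylphosphine (Josiphos, 6 mol%; the ligand enantiomer that gives the 4S adduct is used), t-BuOMe, −72 °C; aq NH4Cl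
Reagents that add atoms: isobutylmagnesium bromide, CC(C)C[Mg]Br
Why: Copper-catalysed asymmetric conjugate addition of a primary Grignard reagent to a coumarin, in which the chiral ferrocenyl diphosphine–copper complex controls the face of β-attack and so sets the benzylic centre (4S), while the lactone survives at −72 °C.

Step 2
Reactants: 2 (4S)-5,7-dimethoxy-4-(2-methylpropyl)-3,4-dihydro-2H-chromen-2-one
Product: 4 (3S,4S)-5,7-dimethoxy-4-(2-methylpropyl)-3-(prop-2-en-1-yl)-3,4-dihydro-2H-chromen-2-one (3,4-trans), via lithium enolate 3 (not isolated)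
Conditions: LiN(SiMe3)2, THF, −78 °C; then allyl bromide, −78 → −40 °C
Reagents that add atoms: allyl bromide, C=CCBr
Why: Lactone enolate alkylation in which allyl bromide should enter anti to the 4-isobutyl group, which the peri 5-methoxy group forces pseudoaxial, giving the 3,4-trans lactone (this C3 configuration is erased again in step 3).

Step 3
Reactants: 4 (3S,4S)-5,7-dimethoxy-4-(2-methylpropyl)-3-(prop-2-en-1-yl)-3,4-dihydro-2H-chromen-2-one
Product: 6 (3R,4R)-5,7-dimethoxy-3-methyl-4-(2-methylpropyl)-3-(prop-2-en-1-yl)-3,4-dihydro-2H-chromen-2-one (methyl trans, allyl cis to isobutyl), via lithium enolate 5 (not isolated)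
Conditions: LiN(SiMe3)2, THF–DMPU, −78 °C; then MeI, −78 → −30 °C
Reagents that add atoms: iodomethane, CI
Why: Second enolate alkylation that creates the quaternary centre, where the planar enolate is shielded on one face by the pseudoaxial isobutyl group, so the small, reactive iodomethane should add anti to it and leave methyl trans and the allyl chain cis to isobutyl.

Step 4
Reactants: 6 (3R,4R)-5,7-dimethoxy-3-methyl-4-(2-methylpropyl)-3-(prop-2-en-1-yl)-3,4-dihydro-2H-chromen-2-one
Product: 7 (3R,4R)-5,7-dimethoxy-3-methyl-4-(2-methylpropyl)-3-(prop-2-en-1-yl)-3,4-dihydro-2H-chromen-2-ol (lactol, both anomers)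
Conditions: i-Bu2AlH, toluene, −78 °C; aq potassium sodium tartrate work-up
Reagents that add atoms: none
Why: Partial reduction of an aryl lactone to the lactol with i-Bu2AlH at −78 °C, where the tetrahedral aluminate persists until work-up and the anomeric centre is of no consequence.

Step 5
Reactants: 7 (3R,4R)-lactol
Product: 9 2-[(4R,5S)-4-ethynyl-4,7-dimethyloct-1-en-5-yl]-1,3,5-trimethoxybenzene, via phenol alkyne 8 (not isolated)
Conditions: dimethyl (1-diazo-2-oxopropyl)phosphonate, K2CO3, MeOH, 0 °C → rt; then solvent switch to DMF, K2CO3, MeI, rt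
Reagents that add atoms: dimethyl (1-diazo-2-oxopropyl)phosphonate, COP(=O)(OC)C(=[N+]=[N-])C(C)=O; iodomethane, CI
Why: Ohira–Bestmann (Seyferth–Gilbert) homologation in which carbonate opens the phenolic lactol to the non-enolisable phenoxide aldehyde that the diazomethylphosphonate anion converts into the terminal alkyne, after which Williamson methylation caps the freed phenoxide to give the symmetric trimethoxyphenyl group.

Step 6
Reactants: 9 2-[(4R,5S)-4-ethynyl-4,7-dimethyloct-1-en-5-yl]-1,3,5-trimethoxybenzene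
Product: 11 (5R)-5-methyl-5-[(1S)-3-methyl-1-(2,4,6-trimethoxyphenyl)butyl]oct-7-en-3-yn-2-one, via lithium acetylide 10 (not isolated)
Conditions: n-BuLi, THF, −78 °C; then N-methoxy-N-methylacetamide, −78 → 0 °C; aq NH4Cl
Reagents that add atoms: N-methoxy-N-methylacetamide, CC(=O)N(C)OC
Why: Acylation of the lithium acetylide with a Weinreb amide, whose chelated tetrahedral adduct prevents over-addition, gives the methyl ynone.

Step 7
Reactants: 11 (5R)-ynone
Product: 12 (2S,5R)-5-methyl-5-[(1S)-3-methyl-1-(2,4,6-trimethoxyphenyl)butyl]oct-7-en-3-yn-2-ol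
Conditions: Ru[(S,S)-TsDPEN](p-cymene) (1 mol%), i-PrOH, rt
Reagents that add atoms: none
Why: Noyori asymmetric transfer hydrogenation of an ynone, in which the (S,S)-TsDPEN ruthenium hydride should deliver hydride under catalyst control to give the (S)-propargylic alcohol without touching the terminal alkene or the alkyne.

Step 8
Reactants: 12 (2S,5R)-propargylic alcohol
Product: 14 (4R,7S)-4-methyl-4-[(1S)-3-methyl-1-(2,4,6-trimethoxyphenyl)butyl]oct-5-yne-1,7-diol, via bis-boryl adduct 13 (not isolated)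
Conditions: 9-BBN (2.5 equiv), THF, 0 °C → rt; then aq NaOH, H2O2, 0 °C
Reagents that add atoms: hydrogen peroxide, OO
Why: Hydroboration–oxidation in which 9-BBN should add anti-Markovnikov to the terminal alkene much faster than to the internal alkyne flanked by the quaternary carbon, and oxidation gives the primary alcohol.

Step 9
Reactants: 14 (4R,7S)-diol
Product: 15 (4R,7S)-7-hydroxy-4-methyl-4-[(1S)-3-methyl-1-(2,4,6-trimethoxyphenyl)butyl]oct-5-ynal
Conditions: [Cu(MeCN)4]OTf (5 mol%), 2,2′-bipyridine, TEMPO, N-methylimidazole, MeCN, air, rt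
Reagents that add atoms: none
Why: Copper/nitroxyl aerobic alcohol oxidation (Stahl oxidation), which is selective for the unhindered primary alcohol over the secondary propargylic alcohol and stops at the aldehyde.

Step 10
Reactants: 16 methyl 2-[bis(2,2,2-trifluoroethoxy)phosphoryl]acetate
Product: 18 methyl 2-[bis(2,2,2-trifluoroethoxy)phosphoryl]-2-bromoacetate, via lithium salt 17 (not isolated)
Conditions: LiN(SiMe3)2, THF, −78 °C; then transfer into Br2, THF, −78 °C
Reagents that add atoms: bromine, BrBr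
Why: α-Bromination of the phosphonoacetate anion, where inverse addition into bromine keeps the product away from unreacted anion and so should avoid proton transfer and dibromination.

Step 11
Reactants: 15 (4R,7S)-hydroxy aldehyde; 18 methyl 2-[bis(2,2,2-trifluoroethoxy)phosphoryl]-2-bromoacetate
Product: 20 methyl (2E,6R,9S)-2-bromo-9-hydroxy-6-methyl-6-[(1S)-3-methyl-1-(2,4,6-trimethoxyphenyl)butyl]dec-2-en-7-ynoate, via potassium salt 19 (not isolated)
Conditions: 18, t-BuOK, 18-crown-6, THF, −78 °C; then 15, −78 °C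
Reagents that add atoms: none
Why: Horner–Wadsworth–Emmons olefination in the Still–Gennari mode, in which the bis(trifluoroethyl) phosphonate under dissociating conditions should eliminate from the kinetic adduct and place the ester cis to the chain, which for the α-bromo reagent is the (E)-α-bromoenoate.

Step 12
Reactants: 20 (E)-α-bromoenoate
Product: 21 methyl (2Z,6R,9S)-2-ethenyl-9-hydroxy-6-methyl-6-[(1S)-3-methyl-1-(2,4,6-trimethoxyphenyl)butyl]dec-2-en-7-ynoate
Conditions: CH2=CHSnBu3, Pd2(dba)3 (cat.), AsPh3, CuI, NMP, rt, dark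
Reagents that add atoms: tributyl(vinyl)stannane, C=C[Sn](CCCC)(CCCC)CCCC
Why: Stille coupling with retention of alkene geometry gives the (Z)-2-vinyl enoate, in which the chain is trans to the vinyl group (the outside position of the future diene), and intramolecular carbopalladation of the alkyne is excluded because palladium sits trans to the tether.

Step 13
Reactants: 21 (2Z,6R,9S)-dienoate propargylic alcohol
Product: 24 methyl (2Z,6S)-2-ethenyl-6-methyl-6-[(1S)-3-methyl-1-(2,4,6-trimethoxyphenyl)butyl]deca-2,7,8-trienoate with an (Sa)-configured (P) 7,8-allene, via sulfonylhydrazine 22 (not isolated), via diazene 23 (not isolated)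
Conditions: PPh3, diethyl azodicarboxylate, THF, −15 °C; 21; then 2-nitrobenzenesulfonylhydrazide, −15 °C → 23 °C; filtered through silica and used at once
Reagents that add atoms: none
Why: Myers allene synthesis, in which Mitsunobu displacement by the sulfonylhydrazide with inversion, loss of sulfinic acid and retro-ene loss of dinitrogen with hydrogen delivery syn to the departing nitrogen add up to an anti SN2′ reduction, so the (S)-carbinol should give the (Sa)-allene by centre-to-axis chirality transfer.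

Step 14
Reactants: 24 (2Z,6S,Sa)-diene–allene
Product: 25 methyl (4R,6S,8aS)-4,6-dimethyl-6-[(1S)-3-methyl-1-(2,4,6-trimethoxyphenyl)butyl]-3,4,6,7,8,8a-hexahydronaphthalene-1-carboxylate
Conditions: toluene (0.005 M, degassed), 2,6-di-tert-butyl-4-methylphenol, 120 °C, sealed tube
Reagents that add atoms: none
Why: Thermal, concerted, suprafacial [4+2] cycloaddition (intramolecular Diels–Alder reaction) with inverse electron demand: the ester-lowered LUMO of the 2-(methoxycarbonyl)diene meets the HOMO of the strained, methyl-substituted remote π bond of the allene, and the diene termini bond to the central and to the methyl-bearing allene carbons. The closest known reaction type is the thermal intramolecular Diels–Alder reaction of tethered allenes through their distal π bond (allenyl ethers, allenamides), and the rhodium-catalysed [4+2] reaction of all-carbon diene–allenes follows the same regiochemistry. Ring B closes as the cyclohexene of the [4+2] event itself, and ring A closes through the three-atom tether as a six-membered ring that keeps the proximal allene π bond as its trisubstituted alkene. The methyl-bearing stereocentre is fixed by the (Sa) allene axis, because the tether allows attack only on the face of the distal π bond that is syn to the quaternary carbon; the ring-fusion CH is set relative to the quaternary centre by a half-chair tether in which the large arylalkyl group lies pseudoequatorial and the methyl pseudoaxial. The step needs periselectivity for the distal over the proximal allene π bond (secured by the neopentyl congestion at the proximal bond and by the six- rather than five-membered tether ring) and cycloaddition faster than diene dimerisation (secured by high dilution, the inhibitor and the β-alkyl group that makes the acrylate part a poor dienophile).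

Step 15
Reactants: 25 hexahydronaphthalene enoate
Product: 26 methyl (1S,4R,6S,8aR)-4,6-dimethyl-6-[(1S)-3-methyl-1-(2,4,6-trimethoxyphenyl)butyl]-1,2,3,4,6,7,8,8a-octahydronaphthalene-1-carboxylate
Conditions: Mg turnings, MeOH, 0 → 50 °C
Reagents that add atoms: none
Why: Dissolving-metal conjugate reduction (Mg/MeOH) is specific for the α,β-unsaturated ester and leaves the isolated trisubstituted alkene, and the Mg(OMe)2 formed should equilibrate the new centre to the equatorial ester cis to the ring-fusion hydrogen, the epimer also expected from protonation anti to the axial ring methyl.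

Step 16
Reactants: 26 octahydronaphthalene ester
Product: 27 methyl (1S,4R,6S,8aR)-6-[(1S)-1-(3,5-dibromo-2,4,6-trimethoxyphenyl)-3-methylbutyl]-4,6-dimethyl-1,2,3,4,6,7,8,8a-octahydronaphthalene-1-carboxylate
Conditions: NBS (2.1 equiv), MeCN, 0 °C, dark
Reagents that add atoms: N-bromosuccinimide, O=C1CCC(=O)N1Br
Why: Electrophilic aromatic bromination with NBS, in which the two ring positions flanked by methoxy groups are far more nucleophilic than the neopentyl-shielded trisubstituted alkene, so both are brominated.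

Step 17
Reactants: 27 dibromo ester
Product: 28 2-[(1S,4R,6S,8aR)-6-[(1S)-1-(3,5-dibromo-2,4,6-trimethoxyphenyl)-3-methylbutyl]-4,6-dimethyl-1,2,3,4,6,7,8,8a-octahydronaphthalen-1-yl]propan-2-ol
Conditions: MeMgBr, CeCl3, THF, 0 °C → rt
Reagents that add atoms: methylmagnesium bromide, C[Mg]Br
Why: Double addition of a weakly basic methylcerium/magnesium reagent to the ester gives the tertiary alcohol without enolising the ester (no epimerisation) and without bromine–metal exchange.

Step 18
Reactants: 28 dibromo tertiary alcohol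
Product: 30 5-[(1S)-1-[(2S,4aR,5S,8R)-5-(2-hydroxypropan-2-yl)-2,8-dimethyl-2,3,4,4a,5,6,7,8-octahydronaphthalen-2-yl]-3-methylbutyl]-2,4,6-trimethoxybenzene-1,3-dicarbaldehyde, via trilithio species 29 (not isolated)
Conditions: t-BuLi (5.2 equiv), THF, −78 °C; then DMF, −78 → 0 °C; aq NH4Cl
Reagents that add atoms: N,N-dimethylformamide, CN(C)C=O
Why: Bromine–lithium exchange on both aryl bromides after deprotonation of the alcohol, followed by formylation of the aryllithiums with DMF (Bouveault aldehyde synthesis), gives the dialdehyde.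

Step 19
Reactants: 30 trimethoxy dialdehyde
Product: 31 2,4,6-trihydroxy-5-[(1S)-1-[(2S,4aR,5S,8R)-5-(2-hydroxypropan-2-yl)-2,8-dimethyl-2,3,4,4a,5,6,7,8-octahydronaphthalen-2-yl]-3-methylbutyl]benzene-1,3-dicarbaldehyde (CNP0200991.2)
Conditions: NaSEt (excess), DMF, 110 °C; then cold dilute HCl
Reagents that add atoms: none
Why: Nucleophilic demethylation (SN2 at methyl) of the three aryl methyl ethers by ethanethiolate, each activated by an ortho or para formyl group, under basic conditions that spare the tertiary alcohol and the alkene.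

**Compound list**

1 | 5,7-dimethoxycoumarin | COc1cc(OC)c2ccc(=O)oc2c1 | starting material
2 | (4S)-5,7-dimethoxy-4-(2-methylpropyl)-3,4-dihydro-2H-chromen-2-one | CC(C)C[C@H]1CC(=O)Oc2cc(OC)cc(OC)c12 | intermediate
3 | lithium enolate of 2 | CC(C)C[C@H]1C=C([O-])Oc2cc(OC)cc(OC)c12.[Li+] | intermediate
4 | (3S,4S)-5,7-dimethoxy-4-(2-methylpropyl)-3-(prop-2-en-1-yl)-3,4-dihydro-2H-chromen-2-one | CC(C)C[C@H]1[C@H](CC=C)C(=O)Oc2cc(OC)cc(OC)c12 | intermediate
5 | lithium enolate of 4 | CC(C)C[C@H]1C(CC=C)=C([O-])Oc2cc(OC)cc(OC)c12.[Li+] | intermediate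
6 | (3R,4R)-5,7-dimethoxy-3-methyl-4-(2-methylpropyl)-3-(prop-2-en-1-yl)-3,4-dihydro-2H-chromen-2-one | CC(C)C[C@H]1[C@](CC=C)(C)C(=O)Oc2cc(OC)cc(OC)c12 | intermediate
7 | (3R,4R)-5,7-dimethoxy-3-methyl-4-(2-methylpropyl)-3-(prop-2-en-1-yl)-3,4-dihydro-2H-chromen-2-ol (anomer mixture) | CC(C)C[C@H]1[C@](CC=C)(C)C(O)Oc2cc(OC)cc(OC)c12 | intermediate
8 | 2-[(4R,5S)-4-ethynyl-4,7-dimethyloct-1-en-5-yl]-3,5-dimethoxyphenol | CC(C)C[C@H](c1c(O)cc(OC)cc1OC)[C@](CC=C)(C)C#C | intermediate
9 | 2-[(4R,5S)-4-ethynyl-4,7-dimethyloct-1-en-5-yl]-1,3,5-trimethoxybenzene | CC(C)C[C@H](c1c(OC)cc(OC)cc1OC)[C@](CC=C)(C)C#C | intermediate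
10 | lithium acetylide of 9 | CC(C)C[C@H](c1c(OC)cc(OC)cc1OC)[C@](CC=C)(C)C#C[Li] | intermediate
11 | (5R)-5-methyl-5-[(1S)-3-methyl-1-(2,4,6-trimethoxyphenyl)butyl]oct-7-en-3-yn-2-one | CC(C)C[C@H](c1c(OC)cc(OC)cc1OC)[C@](CC=C)(C)C#CC(C)=O | intermediate
12 | (2S,5R)-5-methyl-5-[(1S)-3-methyl-1-(2,4,6-trimethoxyphenyl)butyl]oct-7-en-3-yn-2-ol | CC(C)C[C@H](c1c(OC)cc(OC)cc1OC)[C@](CC=C)(C)C#C[C@H](C)O | intermediate
13 | C-boryl/O-boryl bis(9-borabicyclo[3.3.1]nonan-9-yl) adduct of 12 | CC(C)C[C@H](c1c(OC)cc(OC)cc1OC)[C@](CCCB1C2CCCC1CCC2)(C)C#C[C@H](C)OB1C2CCCC1CCC2 | intermediate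
14 | (4R,7S)-4-methyl-4-[(1S)-3-methyl-1-(2,4,6-trimethoxyphenyl)butyl]oct-5-yne-1,7-diol | CC(C)C[C@H](c1c(OC)cc(OC)cc1OC)[C@](CCCO)(C)C#C[C@H](C)O | intermediate
15 | (4R,7S)-7-hydroxy-4-methyl-4-[(1S)-3-methyl-1-(2,4,6-trimethoxyphenyl)butyl]oct-5-ynal | CC(C)C[C@H](c1c(OC)cc(OC)cc1OC)[C@](CCC=O)(C)C#C[C@H](C)O | intermediate
16 | methyl 2-[bis(2,2,2-trifluoroethoxy)phosphoryl]acetate | COC(=O)CP(=O)(OCC(F)(F)F)OCC(F)(F)F | starting material
17 | lithium salt of 16 | COC(=O)[CH-]P(=O)(OCC(F)(F)F)OCC(F)(F)F.[Li+] | intermediate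
18 | methyl 2-[bis(2,2,2-trifluoroethoxy)phosphoryl]-2-bromoacetate | COC(=O)C(Br)P(=O)(OCC(F)(F)F)OCC(F)(F)F | intermediate
19 | potassium salt of 18 | COC(=O)[C-](Br)P(=O)(OCC(F)(F)F)OCC(F)(F)F.[K+] | intermediate
20 | methyl (2E,6R,9S)-2-bromo-9-hydroxy-6-methyl-6-[(1S)-3-methyl-1-(2,4,6-trimethoxyphenyl)butyl]dec-2-en-7-ynoate | CC(C)C[C@H](c1c(OC)cc(OC)cc1OC)[C@](CC/C=C(/Br)C(=O)OC)(C)C#C[C@H](C)O | intermediate
21 | methyl (2Z,6R,9S)-2-ethenyl-9-hydroxy-6-methyl-6-[(1S)-3-methyl-1-(2,4,6-trimethoxyphenyl)butyl]dec-2-en-7-ynoate | CC(C)C[C@H](c1c(OC)cc(OC)cc1OC)[C@](CC/C=C(/C=C)C(=O)OC)(C)C#C[C@H](C)O | intermediate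
22 | (9R)-9-[1-(2-nitrobenzenesulfonyl)hydrazinyl] analogue of 21 (carbinol carbon inverted) | CC(C)C[C@H](c1c(OC)cc(OC)cc1OC)[C@](CC/C=C(/C=C)C(=O)OC)(C)C#C[C@@H](C)N(N)S(=O)(=O)c1ccccc1[N+](=O)[O-] | intermediate
23 | (9R)-9-diazenyl analogue of 21 (propargylic diazene) | CC(C)C[C@H](c1c(OC)cc(OC)cc1OC)[C@](CC/C=C(/C=C)C(=O)OC)(C)C#C[C@@H](C)N=N | intermediate
24 | methyl (2Z,6S)-2-ethenyl-6-methyl-6-[(1S)-3-methyl-1-(2,4,6-trimethoxyphenyl)butyl]deca-2,7,8-trienoate, (Sa)/(P) allene | CC(C)C[C@H](c1c(OC)cc(OC)cc1OC)[C@](CC/C=C(/C=C)C(=O)OC)(C)C([H])=[C@@]=C([H])C | intermediate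
25 | methyl (4R,6S,8aS)-4,6-dimethyl-6-[(1S)-3-methyl-1-(2,4,6-trimethoxyphenyl)butyl]-3,4,6,7,8,8a-hexahydronaphthalene-1-carboxylate | CC(C)C[C@H](c1c(OC)cc(OC)cc1OC)[C@]1(C)C=C2[C@H](C)CC=C(C(=O)OC)[C@H]2CC1 | intermediate
26 | methyl (1S,4R,6S,8aR)-4,6-dimethyl-6-[(1S)-3-methyl-1-(2,4,6-trimethoxyphenyl)butyl]-1,2,3,4,6,7,8,8a-octahydronaphthalene-1-carboxylate | CC(C)C[C@H](c1c(OC)cc(OC)cc1OC)[C@]1(C)C=C2[C@H](C)CC[C@H](C(=O)OC)[C@H]2CC1 | intermediate
27 | methyl (1S,4R,6S,8aR)-6-[(1S)-1-(3,5-dibromo-2,4,6-trimethoxyphenyl)-3-methylbutyl]-4,6-dimethyl-1,2,3,4,6,7,8,8a-octahydronaphthalene-1-carboxylate | CC(C)C[C@H](c1c(OC)c(Br)c(OC)c(Br)c1OC)[C@]1(C)C=C2[C@H](C)CC[C@H](C(=O)OC)[C@H]2CC1 | intermediate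
28 | 2-[(1S,4R,6S,8aR)-6-[(1S)-1-(3,5-dibromo-2,4,6-trimethoxyphenyl)-3-methylbutyl]-4,6-dimethyl-1,2,3,4,6,7,8,8a-octahydronaphthalen-1-yl]propan-2-ol | CC(C)C[C@H](c1c(OC)c(Br)c(OC)c(Br)c1OC)[C@]1(C)C=C2[C@H](C)CC[C@H](C(C)(C)O)[C@H]2CC1 | intermediate
29 | trilithio species from 28 (lithium alkoxide, 3,5-dilithioaryl) | CC(C)C[C@H](c1c(OC)c([Li])c(OC)c([Li])c1OC)[C@]1(C)C=C2[C@H](C)CC[C@H](C(C)(C)O[Li])[C@H]2CC1 | intermediate
30 | 5-[(1S)-1-[(2S,4aR,5S,8R)-5-(2-hydroxypropan-2-yl)-2,8-dimethyl-2,3,4,4a,5,6,7,8-octahydronaphthalen-2-yl]-3-methylbutyl]-2,4,6-trimethoxybenzene-1,3-dicarbaldehyde | CC(C)C[C@H](c1c(OC)c(C=O)c(OC)c(C=O)c1OC)[C@]1(C)C=C2[C@H](C)CC[C@H](C(C)(C)O)[C@H]2CC1 | intermediate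
31 | 2,4,6-trihydroxy-5-[(1S)-1-[(2S,4aR,5S,8R)-5-(2-hydroxypropan-2-yl)-2,8-dimethyl-2,3,4,4a,5,6,7,8-octahydronaphthalen-2-yl]-3-methylbutyl]benzene-1,3-dicarbaldehyde (CNP0200991.2) | CC(C)C[C@H](c1c(O)c(C=O)c(O)c(C=O)c1O)[C@]1(C)C=C2[C@H](C)CC[C@H](C(C)(C)O)[C@H]2CC1 | target

**Step count and risks**

Total step count: 19. Longest linear sequence: 18 steps (steps 1–9 and 11–19, from 1 to 31); step 10 is a one-step side branch.

Steps most likely to fail:

Step 14 (cycloaddition). The cycloaddition may be too slow, so that intermolecular dimerisation of the dienoate or attack on the proximal allene π bond takes over, or facial control at the ring-fusion CH may be weak. The fallback sets out from 21 and comes back at 25. Gold-catalysed Meyer–Schuster rearrangement of the propargylic alcohol (Ph3PAuNTf2, MeOH, toluene, rt) should give the (E)-propenyl ketone methyl (2Z,6R,8E)-2-ethenyl-6-methyl-6-[(1R)-3-methyl-1-(2,4,6-trimethoxyphenyl)butyl]-7-oxodeca-2,8-dienoate F1. Intramolecular Diels–Alder reaction of this trienone (toluene, 80–110 °C, or Me2AlCl, CH2Cl2, −40 °C) through the tether-endo transition state should give the cis-fused keto ester F2, with the ring methyl trans to the ketone carbon as dictated by the E alkene. KN(SiMe3)2 and PhNTf2 (THF, −78 °C) should convert the ketone, which can enolise only toward the ring-fusion CH, into the enol triflate F3. Reduction with Pd(OAc)2, PPh3, Bu3N and HCO2H (DMF, 60 °C) should then give 25.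

Step 1 (asymmetric conjugate addition). Addition may be slow or poorly enantioselective because the peri methoxy group crowds the β-carbon, and 1,2-addition with ring opening may compete. The fallback sets out from 1 and comes back at 2. Racemic 1,4-addition (i-BuMgBr, CuI cat., Me3SiCl, THF, −40 °C) should give racemic 5,7-dimethoxy-4-(2-methylpropyl)-3,4-dihydro-2H-chromen-2-one F4. Aminolysis with (S)-1-phenylethylamine (toluene, 60 °C) gives two diastereomeric phenol amides. The wanted (3S)-3-(2-hydroxy-4,6-dimethoxyphenyl)-5-methyl-N-[(1S)-1-phenylethyl]hexanamide F5 is separated by crystallisation or chromatography from the (3R)-3-(2-hydroxy-4,6-dimethoxyphenyl)-5-methyl-N-[(1S)-1-phenylethyl]hexanamide F6. Acid-mediated relactonisation of F5 (TsOH·H2O, toluene, reflux) returns 2.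

Step 15 (conjugate reduction). Base-induced migration of the skipped diene may occur during the dissolving-metal reduction, or control at the ester-bearing carbon may be incomplete, since the equatorial preference of the ester is only moderate. The fallback sets out from 25 and comes back at 28. Addition of MeMgBr/CeCl3 (THF, 0 °C) to 25 should give the allylic tertiary alcohol 2-[(4R,6S,8aS)-4,6-dimethyl-6-[(1S)-3-methyl-1-(2,4,6-trimethoxyphenyl)butyl]-3,4,6,7,8,8a-hexahydronaphthalen-1-yl]propan-2-ol F7. Hydroxyl-directed hydrogenation with [Ir(cod)(PCy3)(py)]PF6 and H2 (CH2Cl2, rt) reduces only the alkene next to the hydroxyl group, from the face opposite the axial ring methyl, and should give 2-[(1S,4R,6S,8aR)-4,6-dimethyl-6-[(1S)-3-methyl-1-(2,4,6-trimethoxyphenyl)butyl]-1,2,3,4,6,7,8,8a-octahydronaphthalen-1-yl]propan-2-ol F8. Dibromination of F8 with NBS (MeCN, 0 °C) gives 28.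

**Further compounds**

F1 | step 14 | methyl (2Z,6R,8E)-2-ethenyl-6-methyl-6-[(1R)-3-methyl-1-(2,4,6-trimethoxyphenyl)butyl]-7-oxodeca-2,8-dienoate | CC(C)C[C@H](c1c(OC)cc(OC)cc1OC)[C@](CC/C=C(/C=C)C(=O)OC)(C)C(=O)/C=C/C
F2 | step 14 | cis-fused methyl 4,6-dimethyl-6-[3-methyl-1-(2,4,6-trimethoxyphenyl)butyl]-5-oxo-3,4,4a,5,6,7,8,8a-octahydronaphthalene-1-carboxylate (ring-fusion hydrogens cis, ring methyl trans to the ketone carbon) | CC(C)C[C@H](c1c(OC)cc(OC)cc1OC)[C@]1(C)C(=O)[C@H]2[C@H](C)CC=C(C(=O)OC)[C@H]2CC1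
F3 | step 14 | methyl 4,6-dimethyl-6-[3-methyl-1-(2,4,6-trimethoxyphenyl)butyl]-5-(trifluoromethanesulfonyloxy)-3,4,6,7,8,8a-hexahydronaphthalene-1-carboxylate (configured as 25) | CC(C)C[C@H](c1c(OC)cc(OC)cc1OC)[C@]1(C)C(OS(=O)(=O)C(F)(F)F)=C2[C@H](C)CC=C(C(=O)OC)[C@H]2CC1
F4 | step 1 | racemic 5,7-dimethoxy-4-(2-methylpropyl)-3,4-dihydro-2H-chromen-2-one | CC(C)CC1CC(=O)Oc2cc(OC)cc(OC)c12
F5 | step 1 | (3S)-3-(2-hydroxy-4,6-dimethoxyphenyl)-5-methyl-N-[(1S)-1-phenylethyl]hexanamide | CC(C)C[C@@H](CC(=O)N[C@@H](C)c1ccccc1)c1c(O)cc(OC)cc1OC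
F6 | step 1 | (3R)-3-(2-hydroxy-4,6-dimethoxyphenyl)-5-methyl-N-[(1S)-1-phenylethyl]hexanamide | CC(C)C[C@H](CC(=O)N[C@@H](C)c1ccccc1)c1c(O)cc(OC)cc1OC
F7 | step 15 | 2-[(4R,6S,8aS)-4,6-dimethyl-6-[(1S)-3-methyl-1-(2,4,6-trimethoxyphenyl)butyl]-3,4,6,7,8,8a-hexahydronaphthalen-1-yl]propan-2-ol | CC(C)C[C@H](c1c(OC)cc(OC)cc1OC)[C@]1(C)C=C2[C@H](C)CC=C(C(C)(C)O)[C@H]2CC1
F8 | step 15 | 2-[(1S,4R,6S,8aR)-4,6-dimethyl-6-[(1S)-3-methyl-1-(2,4,6-trimethoxyphenyl)butyl]-1,2,3,4,6,7,8,8a-octahydronaphthalen-1-yl]propan-2-ol | CC(C)C[C@H](c1c(OC)cc(OC)cc1OC)[C@]1(C)C=C2[C@H](C)CC[C@H](C(C)(C)O)[C@H]2CC1
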